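**Retrosynthetic overview**
- Target ⇐ its hexamethyl ether; global O-demethylation is the last step.
- Bicyclo[3.2.1]oct-3-ene-2,8-dione core ⇐ an acyclic bis(benzylidene) 2,4,6-triketone, with both carbocycles closed in one flask operation.
- Ring order: the cyclopentanone forms first, by 4π-conrotatory (Nazarov) closure between the two benzylidene carbons (sets both aryl-bearing stereocentres, trans) with hydride interception. The cyclohexenone forms second, by bridged aldol condensation of the acetyl CH3 onto the cinnamoyl C=O (sets both bridgeheads).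
- Bis(benzylidene) triketone ⇐ Knoevenagel with 3,5-dimethoxybenzaldehyde ⇐ C-acylation of 3-(3,4-dimethoxybenzylidene)acetylacetone with 3,4-dimethoxycinnamoyl chloride ⇐ acetylacetone + 3,4-dimethoxybenzaldehyde.

Step 4 is written for whichever hand of the ligand gives the drawn enantiomer, as judged by the observed sense of induction.

**Step 1**
Reactants: 1 acetylacetone (pentane-2,4-dione); 2 3,4-dimethoxybenzaldehyde
Product: 3 3-[(3,4-dimethoxyphenyl)methylidene]pentane-2,4-dione
Conditions: piperidine (10 mol%), AcOH (10 mol%), PhMe, reflux, Dean–Stark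
Reagents that add atoms: none
Why: Knoevenagel condensation of the active methylene of the 1,3-diketone with the aryl aldehyde under piperidinium acetate catalysis with azeotropic water removal; no stereocentre is formed, and the two acetyl groups on the alkylidene carbon are equivalent.

**Step 2**
Reactants: 3 3-[(3,4-dimethoxyphenyl)methylidene]pentane-2,4-dione; 4 (2E)-3-(3,4-dimethoxyphenyl)prop-2-enoic acid
Product: 6 (7E)-8-(3,4-dimethoxyphenyl)-3-[(3,4-dimethoxyphenyl)methylidene]oct-7-ene-2,4,6-trione, via acid chloride 5 (not isolated)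
Conditions: 4, (COCl)2 (1.2 equiv), DMF (cat.), CH2Cl2, 0 °C → rt, evaporate; then 3, MgBr2·OEt2 (2.5 equiv), i-Pr2NEt (3 equiv), CH2Cl2, 0 °C → rt; aq. HCl work-up
Reagents that add atoms: none
Why: Soft-enolization crossed Claisen acylation, in which MgBr2 chelation of the dione lets the amine deprotonate one of the two equivalent acetyl CH3 groups (the only enolizable positions of 3) and the magnesium enolate is C-acylated by acid chloride 5, the new chelated β-diketonate shielding the product from a second acylation; no stereocentre is formed.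

**Step 3**
Reactants: 6 (7E)-8-(3,4-dimethoxyphenyl)-3-[(3,4-dimethoxyphenyl)methylidene]oct-7-ene-2,4,6-trione; 7 3,5-dimethoxybenzaldehyde
Product: 8 (7E)-8-(3,4-dimethoxyphenyl)-3-[(3,4-dimethoxyphenyl)methylidene]-5-[(3,5-dimethoxyphenyl)methylidene]oct-7-ene-2,4,6-trione
Conditions: piperidine (20 mol%), AcOH (20 mol%), 4 Å MS, PhMe, 50 °C
Reagents that add atoms: none
Why: Knoevenagel condensation at the only active methylene of 6 (C5 of the chain, flanked by two ketones); no stereocentre is formed, and the geometry of the two benzylidene groups need not be controlled because they equilibrate under the Lewis acid of step 4.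

**Step 4**
Reactants: 8 (7E)-8-(3,4-dimethoxyphenyl)-3-[(3,4-dimethoxyphenyl)methylidene]-5-[(3,5-dimethoxyphenyl)methylidene]oct-7-ene-2,4,6-trione
Product: 11 (1R,5S,6S,7S)-7-(3,4-dimethoxyphenyl)-6-(3,5-dimethoxyphenyl)-4-[(E)-2-(3,4-dimethoxyphenyl)ethenyl]bicyclo[3.2.1]oct-3-ene-2,8-dione, via trans-triketone 9 (not isolated), via bridged ketol 10 (not isolated)
Conditions: Sc(OTf)3 (10 mol%), Ph-pybox (12 mol%) of the handedness that delivers 9 as drawn, Et3SiH (1.2 equiv), ClCH2CH2Cl, −30 °C → rt; then TsOH·H2O (20 mol%), 60 °C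
Reagents that add atoms: none
Why: Proposed new method: the chiral Sc(OTf)3–pybox Lewis acid chelates a β-diketone unit of 8 and triggers a Nazarov 4π-conrotatory electrocyclization of the pentadienyl cation spanning the two benzylidene carbons, which with both aryl groups outside joins them trans and sets both aryl-bearing stereocentres in the absolute sense fixed by the ligand (torquoselectivity); the oxyallyl cation is then intercepted by hydride from Et3SiH before it can eliminate (closest known reaction types: the silane-terminated reductive Nazarov cyclization and the chiral-Lewis-acid Nazarov cyclization of 2-acyl divinyl ketones), giving triketone 9 whose two acyl-bearing carbons epimerize freely; acid then drives a bridged intramolecular aldol condensation of the acetyl CH3 onto the cinnamoyl C=O (a pyranone cannot form across the ring), which needs both acyl groups cis and should go through the epimer in which the small acetyl group rather than the cinnamoyl group sits cis to its neighbouring aryl group, so that the 3,4-dimethoxyphenyl group ends endo and both bridgeheads are fixed, while dehydration of ketol 10 can only go toward the CH2 because a bridgehead cannot carry the double bond.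

**Step 5**
Reactants: 11 (1R,5S,6S,7S)-7-(3,4-dimethoxyphenyl)-6-(3,5-dimethoxyphenyl)-4-[(E)-2-(3,4-dimethoxyphenyl)ethenyl]bicyclo[3.2.1]oct-3-ene-2,8-dione
Product: 12 (1R,5S,6S,7S)-7-(3,4-dihydroxyphenyl)-6-(3,5-dihydroxyphenyl)-4-[(E)-2-(3,4-dihydroxyphenyl)ethenyl]bicyclo[3.2.1]oct-3-ene-2,8-dione
Conditions: BBr3 (12 equiv), CH2Cl2, −78 → 0 °C; then MeOH, H2O
Reagents that add atoms: none
Why: Lewis-acid aryl methyl ether cleavage (bromide SN2 on the O-methyl of the borane–ether adducts) removes all six methyl groups, as is routine for permethylated stilbenoids, chalcones and curcuminoids carrying enones and styrenes; no stereocentre is touched, since the bridgehead CH groups cannot enolize and the aryl-bearing carbons are not acidic.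

**Compound list**
1 | acetylacetone (pentane-2,4-dione) | CC(=O)CC(C)=O | starting material
2 | 3,4-dimethoxybenzaldehyde | COc1ccc(C=O)cc1OC | starting material
3 | 3-[(3,4-dimethoxyphenyl)methylidene]pentane-2,4-dione | CC(=O)C(=Cc1ccc(OC)c(OC)c1)C(C)=O | intermediate
4 | (2E)-3-(3,4-dimethoxyphenyl)prop-2-enoic acid (3,4-dimethoxycinnamic acid) | COc1ccc(/C=C/C(=O)O)cc1OC | starting material
5 | (2E)-3-(3,4-dimethoxyphenyl)prop-2-enoyl chloride | COc1ccc(/C=C/C(Cl)=O)cc1OC | intermediate
6 | (7E)-8-(3,4-dimethoxyphenyl)-3-[(3,4-dimethoxyphenyl)methylidene]oct-7-ene-2,4,6-trione (benzylidene geometry not fixed, drawn as the triketo tautomer) | CC(=O)C(=Cc1ccc(OC)c(OC)c1)C(=O)CC(=O)/C=C/c1ccc(OC)c(OC)c1 | intermediate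
7 | 3,5-dimethoxybenzaldehyde | COc1cc(C=O)cc(OC)c1 | starting material
8 | (7E)-8-(3,4-dimethoxyphenyl)-3-[(3,4-dimethoxyphenyl)methylidene]-5-[(3,5-dimethoxyphenyl)methylidene]oct-7-ene-2,4,6-trione (both benzylidene geometries not fixed) | CC(=O)C(=Cc1ccc(OC)c(OC)c1)C(=O)C(=Cc1cc(OC)cc(OC)c1)C(=O)/C=C/c1ccc(OC)c(OC)c1 | intermediate
9 | (3S,4S)-2-acetyl-3-(3,4-dimethoxyphenyl)-4-(3,5-dimethoxyphenyl)-5-[(2E)-3-(3,4-dimethoxyphenyl)prop-2-enoyl]cyclopentan-1-one (aryl groups trans; C2 and C5 epimerize) | CC(=O)C1C(=O)C(C(=O)/C=C/c2ccc(OC)c(OC)c2)[C@@H](c2cc(OC)cc(OC)c2)[C@@H]1c1ccc(OC)c(OC)c1 | intermediate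
10 | (1R,5S,6S,7S)-7-(3,4-dimethoxyphenyl)-6-(3,5-dimethoxyphenyl)-4-[(E)-2-(3,4-dimethoxyphenyl)ethenyl]-4-hydroxybicyclo[3.2.1]octane-2,8-dione (carbinol configuration immaterial) | O=C1CC(O)(/C=C/c2ccc(OC)c(OC)c2)[C@H]2C(=O)[C@@H]1[C@@H](c1ccc(OC)c(OC)c1)[C@@H]2c1cc(OC)cc(OC)c1 | intermediate
11 | (1R,5S,6S,7S)-7-(3,4-dimethoxyphenyl)-6-(3,5-dimethoxyphenyl)-4-[(E)-2-(3,4-dimethoxyphenyl)ethenyl]bicyclo[3.2.1]oct-3-ene-2,8-dione (7-aryl endo, 6-aryl exo) | O=C1C=C(/C=C/c2ccc(OC)c(OC)c2)[C@H]2C(=O)[C@@H]1[C@@H](c1ccc(OC)c(OC)c1)[C@@H]2c1cc(OC)cc(OC)c1 | intermediate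
12 | (1R,5S,6S,7S)-7-(3,4-dihydroxyphenyl)-6-(3,5-dihydroxyphenyl)-4-[(E)-2-(3,4-dihydroxyphenyl)ethenyl]bicyclo[3.2.1]oct-3-ene-2,8-dione | O=C1C=C(/C=C/c2ccc(O)c(O)c2)[C@H]2C(=O)[C@@H]1[C@@H](c1ccc(O)c(O)c1)[C@@H]2c1cc(O)cc(O)c1 | target

**Totals and risks**
Total step count: 5. Longest linear sequence: 5 steps (1 → 3 → 6 → 8 → 11 → 12).

The three steps most likely to fail are step 4, step 2 and step 3.

Step 4 is the main gamble. The oxyallyl cation may lose a proton to give a cyclopentenone (destroying one aryl-bearing stereocentre) faster than it takes hydride. The silane may reduce a benzylidene diketone conjugately before cyclization. A second 4π closure through the cinnamoyl ketone can compete. The enantioselectivity and the endo/exo ratio of the aldol are unproven. A reversible Michael addition of the diketone carbon onto the cinnamoyl double bond could hold material back. The fallback sets out from 8 and comes back at 11. SmI2 (2.2 equiv) with t-BuOH in THF at −78 °C couples the two benzylidene carbons reductively (radical-anion cyclization of the electrohydrocyclization type) to the racemic trans-triketone F1. TsOH in toluene at 60 °C then closes the second ring through the racemic bridged ketol F2 to the racemic hexamethyl ether F3. Preparative chromatography on a chiral stationary phase gives 11.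

Step 2 can suffer from O-acylation, double acylation or Michael-type self-condensation of the benzylidene diketone. The fallback sets out from 3 and comes back at 6. The magnesium enolate of 3 (MgBr2·OEt2, i-Pr2NEt) is added to commercial (E)-3,4-dimethoxycinnamaldehyde to give the β-hydroxy ketone F4, and Dess–Martin periodinane oxidizes it to 6.

Step 3 can scramble the two aryl aldehydes by retro-Knoevenagel exchange, or let 6 cyclize early (acetyl CH3 onto the C6 ketone) under amine catalysis. The fallback sets out from 6 and comes back at 8. A MgBr2·OEt2/i-Pr2NEt aldol addition of 6 to 7 at 0 °C gives the β-hydroxy triketone F5, which is dehydrated without amine by TsOH (cat.) over 4 Å MS in CH2Cl2 at rt.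

**Further compounds**
F1 | step 4 | racemic trans-triketone, a 1:1 mixture of 9 and its mirror image (3R,4R)-2-acetyl-3-(3,4-dimethoxyphenyl)-4-(3,5-dimethoxyphenyl)-5-[(2E)-3-(3,4-dimethoxyphenyl)prop-2-enoyl]cyclopentan-1-one; the mirror image is drawn | CC(=O)C1C(=O)C(C(=O)/C=C/c2ccc(OC)c(OC)c2)[C@H](c2cc(OC)cc(OC)c2)[C@H]1c1ccc(OC)c(OC)c1
F2 | step 4 | racemic bridged ketol, a 1:1 mixture of 10 and its (1S,5R,6R,7R) mirror image; the mirror image is drawn | O=C1CC(O)(/C=C/c2ccc(OC)c(OC)c2)[C@@H]2C(=O)[C@H]1[C@H](c1ccc(OC)c(OC)c1)[C@H]2c1cc(OC)cc(OC)c1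
F3 | step 4 | racemic hexamethyl ether, a 1:1 mixture of 11 and its (1S,5R,6R,7R) mirror image; the mirror image is drawn | O=C1C=C(/C=C/c2ccc(OC)c(OC)c2)[C@@H]2C(=O)[C@H]1[C@H](c1ccc(OC)c(OC)c1)[C@H]2c1cc(OC)cc(OC)c1
F4 | step 2 | (7E)-8-(3,4-dimethoxyphenyl)-3-[(3,4-dimethoxyphenyl)methylidene]-6-hydroxyoct-7-ene-2,4-dione (racemic carbinol) | CC(=O)C(=Cc1ccc(OC)c(OC)c1)C(=O)CC(O)/C=C/c1ccc(OC)c(OC)c1
F5 | step 3 | (7E)-8-(3,4-dimethoxyphenyl)-3-[(3,4-dimethoxyphenyl)methylidene]-5-[(3,5-dimethoxyphenyl)(hydroxy)methyl]oct-7-ene-2,4,6-trione (diastereomer mixture) | CC(=O)C(=Cc1ccc(OC)c(OC)c1)C(=O)C(C(O)c1cc(OC)cc(OC)c1)C(=O)/C=C/c1ccc(OC)c(OC)c1
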